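Remark: the SMILES is read literally: 3R, 7R, 10S, 11R, 22S, 14E, 18E. C9 and C12 are cis on the oxirane, so the ring is that of a (10Z)-olefin, and the two termini are heterochiral.

## Structural features

The target is an acyclic C33 trimethylsqualene oxide. Its C24 chain (numbered from the left isopropenyl CH2 as C1) carries methyl groups on C2, C3, C7, C10, C15, C19, C22 and C23 and a methylidene on C6; it has three 1,1-disubstituted alkenes (C1=C2, C6=CH2, C23=CH2), two (E)-trisubstituted alkenes (C14=C15, C18=C19) and one ring, the 10,11-oxirane. C3 (R), C7 (R) and C22 (S) are tertiary allylic CH(CH3) centres, each next to a 1,1-disubstituted alkene; C3 and C7 are 1,5-related, C22 is remote, and the two 3,4-dimethylpent-4-enyl termini are mirror images (3R against 22S). C10 (S) and C11 (R) are adjacent in the trisubstituted oxirane, whose chain branches C9 and C12 are cis; C10 is 1,4 to C7. The oxirane is the fragile group (acid, hydride, hard organometallics), the 1,1-disubstituted alkenes isomerise under acid, and there is no other heteroatom, so every coupling handle must leave without trace. The real difficulty is the set of three isolated methyl-bearing stereocentres, which cannot relay to one another and must each be made together with its methylene group, plus one oxirane to be placed on one of six alkenes. The key step exploits the two units C1=C2–C3H(CH3) and H2C=C6–C7H(CH3) (no ring is involved): each is the SN2′ image of an (E)-2-substituted allylic bromide with the same local geometry and the same (R) sense, so one chiral copper catalyst can form both C–CH3 bonds, both stereocentres and both 1,1-disubstituted alkenes at once, in the way C-methylation of a preformed isoprenoid chain does in the biosynthesis.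

## Logic of the disconnections

In one sentence, the route is a two-fold copper-catalysed enantioselective SN2′ C-methylation of the achiral bis(allylic bromide) 14.

29 ⇒ 28 ⇒ 18 + 26. The C13–H bond is traced back to C13–SO2Ph, and then the C12–C13 bond is cut. This is the tail-to-tail junction of the two isoprenoid halves. The cut gives a left half whose C12 oxygen can direct the oxirane, and a right half that is a simple allylic sulfone. The forward steps need SN2 at a primary triflate faster than attack on the oxirane, and removal of sulfur without moving or isomerising C14=C15.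

18 ⇒ 17 ⇒ 16. The two C–O bonds of the oxirane are cut back to the (Z)-allylic alcohol. The hydroxyl on C12 solves the site problem (one alkene out of three in 16), and the Z geometry gives the cis ring. The forward step must be reagent-controlled, because C7 is too far away to help.

16 ⇒ 15 ⇒ 14 (key). The C3–CH3 and C7–CH3 bonds are cut with allylic transposition. Both stereocentres and both 1,1-disubstituted alkenes disappear, and 14 has no stereocentre, only olefin geometry. The forward step needs SN2′ over SN2 at two sites and the same facial sense (Re) at two centres insulated by a CH2CH2 spacer. It therefore needs catalyst control and an identical (E) arrangement at both allylic bromides.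

14 ⇒ 13 ⇒ 12 ⇒ 11. The C–Br bonds go back to C–OH. The C6a oxygen comes from an ester, and the C1 oxygen from allylic C–H oxidation of the terminal E-methyl. This reduces 14 to a triene ester. The oxidation must pick the isopropylidene end and give the (E)-alcohol.

11 ⇒ 5 + 9, and 9 ⇒ 6 + 7. The C6=C7 bond is cut by olefination and the C5–C6 bond by enolate alkylation. The olefination must give the (E)-enoate, since that geometry later puts CH2Br trans to C8.

5 ⇒ 3 ⇒ 2 ⇒ 1. The distal alkene of 1 is cleaved to the C7 aldehyde. 1 supplies C7–C12 with the Z alkene and the C12 oxygen ready-made. The epoxidation must be selective for the distal alkene.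

26 ⇒ 25 ⇒ 24 ⇒ 23 ⇒ 22 ⇒ 21 ⇒ 20 ⇒ 19. The right half repeats the same C–CH3 cut at C22 on the mono-bromide 22, with the enantiomeric catalyst (Si face, S). 19 supplies C13–C24 with both E alkenes. The demands are the same as for the key step, at one site.

## Other disconnections considered

Alternative 1: the first plan to come to mind. Cut the C6=CH2 bond and C5–C6: ketone A1 from Weinreb amide A2 (C7 set by auxiliary-controlled enolate alkylation) and the Grignard reagent of bromide A3 (C3 from the chiral pool), then methylenation of A1 to reach 15; C22 is made a third time in the same way. The forward key step is acylation followed by methylenation of an α-stereogenic ketone. The chosen plan is preferred for three reasons: this route spends one stoichiometric source of chirality per stereocentre; methylenation of a hindered, enolisable α-methyl ketone puts C7 at risk of epimerisation under basic ylide conditions; and no alkene arises together with its stereocentre, so the count of steps is higher.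

Alternative 2: cut C3–C4 and C7–C8 by [3,3]-sigmatropic rearrangement. Johnson–Claisen rearrangement of a 2-substituted (E)-but-2-en-1-ol such as A4 with triethyl orthoacetate gives exactly the motif CH2=C(R)–CH(CH3)–CH2–CO2Et, as in A5, and could be iterated along C1–C9. The defect is mechanistic: the carbinol carbon becomes the =CH2 carbon, so the chair transition state has no stereocentre to transfer and A5 would be racemic. Absolute control would have to come from a chiral controller on an unsubstituted acetate-type enolate, which has little to discriminate. Each iteration also needs several steps to rebuild the next allylic alcohol.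

Alternative 3: unite the halves first and cut all three C–CH3 bonds at once on the C30 tris(allylic bromide) A6. A single catalyst would give the same local sense at three equivalent (E)-allylic sites and therefore the (3R,7R,22R) hydrocarbon A7, whereas the target needs 22S. In addition, the oxirane cannot be present during the Grignard/copper step and cannot be placed selectively afterwards on a hexaene without a hydroxyl handle. The chosen plan keeps the idea but splits it 2 + 1 over the two halves, with enantiomeric ligands, and keeps the C12 hydroxyl for the epoxidation.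

Key step: step 9

Remark: half-converted species of the two-fold steps 7–9 are transient mixtures of positional isomers and are not numbered; carbanions prepared in a separate operation (steps 4, 5, 20) and the glycol of step 3 are numbered as non-isolated intermediates.

Remark: the ligand antipode in steps 9 and 16 is defined by the face that must be attacked (Re at C3 and C7 of 14, Si at C22 of 22) and is to be assigned on a simple (E)-allylic bromide before use.

## Route

Step 1
Reactants: 1 nerol, (2Z)-3,7-dimethylocta-2,6-dien-1-ol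
Product: 2 tert-butyl{[(2Z)-3,7-dimethylocta-2,6-dien-1-yl]oxy}diphenylsilane
Conditions: TBDPSCl, imidazole, DMF, 0 °C → rt
Reagents that add atoms: tert-butyl(chloro)diphenylsilane, CC(C)(C)[Si](Cl)(c1ccccc1)c1ccccc1
Why: Imidazole-promoted O-silylation of a primary allylic alcohol; the TBDPS ether should survive peracid, periodic acid, hydride, Appel conditions and the Grignard/copper step, and it is not a leaving group in allylic substitution.

Step 2
Reactants: 2 tert-butyl{[(2Z)-3,7-dimethylocta-2,6-dien-1-yl]oxy}diphenylsilane
Product: 3 tert-butyl{[(2Z)-5-(3,3-dimethyloxiran-2-yl)-3-methylpent-2-en-1-yl]oxy}diphenylsilane (racemic at the oxirane CH)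
Conditions: mCPBA (1.0 equiv), CH2Cl2, −20 → 0 °C
Reagents that add atoms: 3-chloroperoxybenzoic acid, OOC(=O)c1cccc(Cl)c1
Why: Prilezhaev epoxidation; the distal trisubstituted alkene is the more nucleophilic one because the proximal alkene is deactivated by the allylic silyloxy group, so mono-epoxidation should be regioselective; the new centre is racemic and is destroyed in step 3.

Step 3
Reactants: 3 tert-butyl{[(2Z)-5-(3,3-dimethyloxiran-2-yl)-3-methylpent-2-en-1-yl]oxy}diphenylsilane
Product: 5 (4Z)-6-[(tert-butyldiphenylsilyl)oxy]-4-methylhex-4-enal, via vicinal diol 4 (not isolated)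
Conditions: H5IO6, THF–H2O, 0 °C
Reagents that add atoms: none
Why: Acid-assisted hydration of the oxirane (water at the tertiary carbon) followed by periodate glycol cleavage in the same flask; the aldehyde oxygen is the former oxirane oxygen, and the Z alkene and the silyl ether should be untouched at 0 °C.

Step 4
Reactants: 6 triethyl phosphonoacetate; 7 5-bromo-2-methylpent-2-ene
Product: 9 ethyl 2-(diethoxyphosphoryl)-6-methylhept-5-enoate (racemic), via sodium phosphonoacetate enolate 8 (not isolated)
Conditions: NaH, DMF, 0 °C; then 7, 50 °C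
Reagents that add atoms: none
Why: SN2 C-alkylation of a stabilised phosphonoacetate enolate by a primary bromide; a slight excess of enolate should limit dialkylation, and the racemic α-centre becomes sp2 in step 5.

Step 5
Reactants: 9 ethyl 2-(diethoxyphosphoryl)-6-methylhept-5-enoate; 5 (4Z)-6-[(tert-butyldiphenylsilyl)oxy]-4-methylhex-4-enal
Product: 11 ethyl (2E,6Z)-8-[(tert-butyldiphenylsilyl)oxy]-6-methyl-2-(4-methylpent-3-en-1-yl)octa-2,6-dienoate, via sodium phosphonate carbanion 10 (not isolated)
Conditions: NaH, THF, 0 °C; then 5, 0 °C → rt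
Reagents that add atoms: none
Why: Horner–Wadsworth–Emmons olefination; reversible addition and thermodynamic control of the oxaphosphetane should favour the (E)-enoate (ester trans to C8), which is the geometry that later places CH2Br trans to C8; the minor Z isomer should be separable by chromatography.

Step 6
Reactants: 11 ethyl (2E,6Z)-8-[(tert-butyldiphenylsilyl)oxy]-6-methyl-2-(4-methylpent-3-en-1-yl)octa-2,6-dienoate
Product: 12 ethyl (2E,6Z)-8-[(tert-butyldiphenylsilyl)oxy]-2-[(3E)-5-hydroxy-4-methylpent-3-en-1-yl]-6-methylocta-2,6-dienoate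
Conditions: SeO2 (0.5 equiv), t-BuOOH, salicylic acid (cat.), CH2Cl2, 0 °C → rt
Reagents that add atoms: selenium dioxide, O=[Se]=O (oxygen-transfer agent); tert-butyl hydroperoxide, CC(C)(C)OO (terminal oxidant)
Why: Selenium dioxide allylic oxidation (ene reaction, then [2,3]-sigmatropic shift); the isopropylidene end is the most electron-rich alkene, whereas the enoate C=C and the alkene next to the silyloxy group are deactivated, and the ordered [2,3] step should deliver the (E)-allylic alcohol from the E-methyl group.

Step 7
Reactants: 12 ethyl (2E,6Z)-8-[(tert-butyldiphenylsilyl)oxy]-2-[(3E)-5-hydroxy-4-methylpent-3-en-1-yl]-6-methylocta-2,6-dienoate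
Product: 13 (2E,6E,10Z)-12-[(tert-butyldiphenylsilyl)oxy]-6-(hydroxymethyl)-2,10-dimethyldodeca-2,6,10-trien-1-ol
Conditions: DIBAL-H (4 equiv), CH2Cl2, −78 °C; Rochelle salt work-up
Reagents that add atoms: none
Why: 1,2-Reduction of a conjugated ester to the allylic alcohol with retention of olefin geometry; material over-oxidised to the aldehyde level in step 6 would converge on the same diol.

Step 8
Reactants: 13 (2E,6E,10Z)-12-[(tert-butyldiphenylsilyl)oxy]-6-(hydroxymethyl)-2,10-dimethyldodeca-2,6,10-trien-1-ol
Product: 14 tert-butyl{[(2Z,6E,10E)-12-bromo-7-(bromomethyl)-3,11-dimethyldodeca-2,6,10-trien-1-yl]oxy}diphenylsilane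
Conditions: CBr4, PPh3, CH2Cl2, 0 °C; used without storage
Reagents that add atoms: carbon tetrabromide, BrC(Br)(Br)Br
Why: Two-fold Appel bromination of primary allylic alcohols under neutral conditions; direct SN2 displacement of the oxyphosphonium group should leave the double bonds in place with unchanged geometry.

Step 9
Reactants: 14 tert-butyl{[(2Z,6E,10E)-12-bromo-7-(bromomethyl)-3,11-dimethyldodeca-2,6,10-trien-1-yl]oxy}diphenylsilane
Product: 15 tert-butyldiphenyl{[(2Z,6R,10R)-3,6,10,11-tetramethyl-7-methylidenedodeca-2,11-dien-1-yl]oxy}silane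
Conditions: CuBr·SMe2 (5 mol %), Taniaphos-type ferrocenyl diphosphine (6 mol %, Re-selective antipode), MeMgBr (2.6 equiv, slow addition), CH2Cl2, −78 °C
Reagents that add atoms: methylmagnesium bromide, C[Mg]Br
Why: MeMgBr transmetalates to a chiral methylcopper(I) complex, which at each allylic bromide binds the alkene, adds oxidatively anti to bromide to give a σ-allyl copper(III) at the γ-carbon (C3 or C7) and then eliminates reductively, so that the C–CH3 bond forms while the double bond moves to the 1,1-disubstituted position. The closest known reaction type is the copper-catalysed enantioselective SN2′ alkylation of (E)-allylic and β-substituted allylic halides with Grignard reagents. No ring is closed. C3 and C7 are each set by the catalyst alone through Re-face delivery of methyl (R at both); the centres are insulated by a CH2CH2 spacer, and one ligand antipode serves both because both sites have the same (E) arrangement with CH2Br trans to the γ-alkyl chain. The step needs SN2′ over SN2 at both sites, which the bromide leaving group, the non-coordinating solvent, low temperature and a low stationary Grignard concentration should secure, the γ-carbons being unhindered CH termini. Two independent catalyst-controlled events should amplify the enantiomeric purity of the (R,R) product statistically, with facial errors appearing mainly as the (R,S)/(S,R) diastereomer. The (Z)-alkene next to the silyloxy group should be inert, since a silyl ether does not ionise under these conditions.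

Step 10
Reactants: 15 tert-butyldiphenyl{[(2Z,6R,10R)-3,6,10,11-tetramethyl-7-methylidenedodeca-2,11-dien-1-yl]oxy}silane
Product: 16 (2Z,6R,10R)-3,6,10,11-tetramethyl-7-methylidenedodeca-2,11-dien-1-ol
Conditions: TBAF, THF, 0 °C → rt
Reagents that add atoms: none
Why: Fluoride-induced Si–O cleavage driven by the Si–F bond; no other group in 15 reacts with TBAF.

Step 11
Reactants: 16 (2Z,6R,10R)-3,6,10,11-tetramethyl-7-methylidenedodeca-2,11-dien-1-ol
Product: 17 {(2R,3S)-3-methyl-3-[(3R,7R)-3,7,8-trimethyl-4-methylidenenon-8-en-1-yl]oxiran-2-yl}methanol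
Conditions: Ti(OiPr)4 (10 mol %), D-(−)-diethyl tartrate (12 mol %), t-BuOOH, 4 Å MS, CH2Cl2, −20 °C
Reagents that add atoms: tert-butyl hydroperoxide, CC(C)(C)OO
Why: Sharpless asymmetric epoxidation; the titanium tartrate binds the allylic alcohol, so only C10=C11 is oxidised and the two 1,1-disubstituted alkenes are ignored; D-(−)-tartrate should deliver oxygen to the face that gives C11 R and C10 S, and the Z geometry becomes the cis oxirane, under reagent control with no influence from the remote C7.

Step 12
Reactants: 17 {(2R,3S)-3-methyl-3-[(3R,7R)-3,7,8-trimethyl-4-methylidenenon-8-en-1-yl]oxiran-2-yl}methanol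
Product: 18 {(2R,3S)-3-methyl-3-[(3R,7R)-3,7,8-trimethyl-4-methylidenenon-8-en-1-yl]oxiran-2-yl}methyl trifluoromethanesulfonate
Conditions: Tf2O, 2,6-lutidine, CH2Cl2, −78 °C; cold work-up, used at once
Reagents that add atoms: trifluoromethanesulfonic anhydride, O=S(=O)(OS(=O)(=O)C(F)(F)F)C(F)(F)F
Why: O-Sulfonylation of the primary alcohol with a hindered base at low temperature; the 2,3-epoxy triflate is a very reactive SN2 electrophile and is therefore not purified.

Step 13
Reactants: 19 (2E,6E)-farnesol, (2E,6E)-3,7,11-trimethyldodeca-2,6,10-trien-1-ol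
Product: 20 tert-butyldiphenyl{[(2E,6E)-3,7,11-trimethyldodeca-2,6,10-trien-1-yl]oxy}silane
Conditions: TBDPSCl, imidazole, DMF, 0 °C → rt
Reagents that add atoms: tert-butyl(chloro)diphenylsilane, CC(C)(C)[Si](Cl)(c1ccccc1)c1ccccc1
Why: O-Silylation as in step 1; the ether masks C13 through oxidation, bromination and the Grignard/copper step.

Step 14
Reactants: 20 tert-butyldiphenyl{[(2E,6E)-3,7,11-trimethyldodeca-2,6,10-trien-1-yl]oxy}silane
Product: 21 (2E,6E,10E)-12-[(tert-butyldiphenylsilyl)oxy]-2,6,10-trimethyldodeca-2,6,10-trien-1-ol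
Conditions: SeO2 (0.5 equiv), t-BuOOH, salicylic acid (cat.), CH2Cl2, 0 °C → rt
Reagents that add atoms: selenium dioxide, O=[Se]=O (oxygen-transfer agent); tert-butyl hydroperoxide, CC(C)(C)OO (terminal oxidant)
Why: Selenium dioxide allylic oxidation at the E-methyl of the terminal isopropylidene group, the most accessible and electron-rich site; the alkene next to the silyloxy group is deactivated and the internal alkene is slower, so the (E)-alcohol should be the main product at partial conversion.

Step 15
Reactants: 21 (2E,6E,10E)-12-[(tert-butyldiphenylsilyl)oxy]-2,6,10-trimethyldodeca-2,6,10-trien-1-ol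
Product: 22 tert-butyl{[(2E,6E,10E)-12-bromo-3,7,11-trimethyldodeca-2,6,10-trien-1-yl]oxy}diphenylsilane
Conditions: CBr4, PPh3, CH2Cl2, 0 °C; used without storage
Reagents that add atoms: carbon tetrabromide, BrC(Br)(Br)Br
Why: Appel bromination of a primary allylic alcohol, as in step 8, without transposition.

Step 16
Reactants: 22 tert-butyl{[(2E,6E,10E)-12-bromo-3,7,11-trimethyldodeca-2,6,10-trien-1-yl]oxy}diphenylsilane
Product: 23 tert-butyldiphenyl{[(2E,6E,10S)-3,7,10,11-tetramethyldodeca-2,6,11-trien-1-yl]oxy}silane
Conditions: CuBr·SMe2 (5 mol %), enantiomeric Taniaphos-type ligand (6 mol %, Si-selective antipode), MeMgBr (1.3 equiv, slow addition), CH2Cl2, −78 °C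
Reagents that add atoms: methylmagnesium bromide, C[Mg]Br
Why: The same copper-catalysed enantioselective SN2′ methylation as in step 9 at a single site; the mirror-image ligand should deliver methyl to the Si face of C22 and give the S centre that the heterochiral terminus needs, and the other alkenes and the silyl ether are not electrophiles.

Step 17
Reactants: 23 tert-butyldiphenyl{[(2E,6E,10S)-3,7,10,11-tetramethyldodeca-2,6,11-trien-1-yl]oxy}silane
Product: 24 (2E,6E,10S)-3,7,10,11-tetramethyldodeca-2,6,11-trien-1-ol
Conditions: TBAF, THF, 0 °C → rt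
Reagents that add atoms: none
Why: Fluoride-induced desilylation as in step 10.

Step 18
Reactants: 24 (2E,6E,10S)-3,7,10,11-tetramethyldodeca-2,6,11-trien-1-ol
Product: 25 (3S,6E,10E)-12-bromo-2,3,6,10-tetramethyldodeca-1,6,10-triene
Conditions: CBr4, PPh3, CH2Cl2, 0 °C; used without storage
Reagents that add atoms: carbon tetrabromide, BrC(Br)(Br)Br
Why: Appel bromination under neutral conditions, which the acid-sensitive 1,1-disubstituted alkene should tolerate; primary allylic alcohols of this type give the unrearranged (E)-bromide.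

Step 19
Reactants: 25 (3S,6E,10E)-12-bromo-2,3,6,10-tetramethyldodeca-1,6,10-triene
Product: 26 {[(2E,6E,10S)-3,7,10,11-tetramethyldodeca-2,6,11-trien-1-yl]sulfonyl}benzene
Conditions: PhSO2Na, DMF, rt
Reagents that add atoms: sodium benzenesulfinate, [Na+].[O-]S(=O)c1ccccc1
Why: S-Alkylation of the ambident sulfinate by a soft primary allylic bromide (SN2) should give the allylic sulfone with the E alkene in place.

Step 20
Reactants: 26 {[(2E,6E,10S)-3,7,10,11-tetramethyldodeca-2,6,11-trien-1-yl]sulfonyl}benzene; 18 {(2R,3S)-3-methyl-3-[(3R,7R)-3,7,8-trimethyl-4-methylidenenon-8-en-1-yl]oxiran-2-yl}methyl trifluoromethanesulfonate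
Product: 28 (2S,3R)-2-methyl-3-[(3E,7E,11S)-2-(benzenesulfonyl)-4,8,11,12-tetramethyltrideca-3,7,12-trien-1-yl]-2-[(3R,7R)-3,7,8-trimethyl-4-methylidenenon-8-en-1-yl]oxirane (both C13 epimers), via lithiated sulfone 27 (not isolated)
Conditions: n-BuLi (1.05 equiv), THF, −78 °C; then 18 in THF, −78 °C; quench at −78 °C
Reagents that add atoms: none
Why: Alkylation of an α-sulfonyl allyl carbanion, which reacts at the carbon bearing sulfur and not at the γ-terminus; the primary triflate should react at −78 °C far faster than the hindered trisubstituted oxirane, so C10 and C11 are untouched, and the mixed C13 centre is erased in step 21.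

Step 21
Reactants: 28 (2S,3R)-2-methyl-3-[(3E,7E,11S)-2-(benzenesulfonyl)-4,8,11,12-tetramethyltrideca-3,7,12-trien-1-yl]-2-[(3R,7R)-3,7,8-trimethyl-4-methylidenenon-8-en-1-yl]oxirane
Product: 29 (2S,3R)-2-methyl-3-[(3E,7E,11S)-4,8,11,12-tetramethyltrideca-3,7,12-trien-1-yl]-2-[(3R,7R)-3,7,8-trimethyl-4-methylidenenon-8-en-1-yl]oxirane (CNP0301430.1)
Conditions: PdCl2(dppp) (10 mol %), LiEt3BH (2.0 equiv), THF, −20 → 0 °C
Reagents that add atoms: none
Why: Palladium-catalysed reductive desulfonylation of an allylic sulfone; ionisation gives a π-allyl palladium and hydride is delivered to the less substituted terminus C13, which should leave C14=C15 in place and E, while low temperature and limited hydride are meant to spare the oxirane, whose only attackable carbon (C11) is flanked by a quaternary centre.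

## Compound list

1 | nerol, (2Z)-3,7-dimethylocta-2,6-dien-1-ol | CC(C)=CCC/C(C)=C\CO | starting material
2 | tert-butyl{[(2Z)-3,7-dimethylocta-2,6-dien-1-yl]oxy}diphenylsilane | CC(C)=CCC/C(C)=C\CO[Si](c1ccccc1)(c1ccccc1)C(C)(C)C | intermediate
3 | tert-butyl{[(2Z)-5-(3,3-dimethyloxiran-2-yl)-3-methylpent-2-en-1-yl]oxy}diphenylsilane (racemic) | CC1(C)OC1CC/C(C)=C\CO[Si](c1ccccc1)(c1ccccc1)C(C)(C)C | intermediate
4 | (6Z)-8-[(tert-butyldiphenylsilyl)oxy]-2,6-dimethyloct-6-ene-2,3-diol (racemic, not isolated) | CC(C)(O)C(O)CC/C(C)=C\CO[Si](c1ccccc1)(c1ccccc1)C(C)(C)C | intermediate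
5 | (4Z)-6-[(tert-butyldiphenylsilyl)oxy]-4-methylhex-4-enal | O=CCC/C(C)=C\CO[Si](c1ccccc1)(c1ccccc1)C(C)(C)C | intermediate
6 | triethyl phosphonoacetate | CCOC(=O)CP(=O)(OCC)OCC | starting material
7 | 5-bromo-2-methylpent-2-ene | CC(C)=CCCBr | starting material
8 | sodium enolate of triethyl phosphonoacetate (not isolated) | CCOC(=O)[CH-]P(=O)(OCC)OCC.[Na+] | intermediate
9 | ethyl 2-(diethoxyphosphoryl)-6-methylhept-5-enoate (racemic) | CCOC(=O)C(CCC=C(C)C)P(=O)(OCC)OCC | intermediate
10 | sodium salt of 9 (not isolated) | CCOC(=O)[C-](CCC=C(C)C)P(=O)(OCC)OCC.[Na+] | intermediate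
11 | ethyl (2E,6Z)-8-[(tert-butyldiphenylsilyl)oxy]-6-methyl-2-(4-methylpent-3-en-1-yl)octa-2,6-dienoate | CCOC(=O)/C(CCC=C(C)C)=C/CC/C(C)=C\CO[Si](c1ccccc1)(c1ccccc1)C(C)(C)C | intermediate
12 | ethyl (2E,6Z)-8-[(tert-butyldiphenylsilyl)oxy]-2-[(3E)-5-hydroxy-4-methylpent-3-en-1-yl]-6-methylocta-2,6-dienoate | CCOC(=O)/C(CC/C=C(\C)CO)=C/CC/C(C)=C\CO[Si](c1ccccc1)(c1ccccc1)C(C)(C)C | intermediate
13 | (2E,6E,10Z)-12-[(tert-butyldiphenylsilyl)oxy]-6-(hydroxymethyl)-2,10-dimethyldodeca-2,6,10-trien-1-ol | OC/C(C)=C/CC/C(CO)=C\CC/C(C)=C\CO[Si](c1ccccc1)(c1ccccc1)C(C)(C)C | intermediate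
14 | tert-butyl{[(2Z,6E,10E)-12-bromo-7-(bromomethyl)-3,11-dimethyldodeca-2,6,10-trien-1-yl]oxy}diphenylsilane | BrC/C(C)=C/CC/C(CBr)=C\CC/C(C)=C\CO[Si](c1ccccc1)(c1ccccc1)C(C)(C)C | intermediate
15 | tert-butyldiphenyl{[(2Z,6R,10R)-3,6,10,11-tetramethyl-7-methylidenedodeca-2,11-dien-1-yl]oxy}silane | C=C(C)[C@H](C)CCC(=C)[C@H](C)CC/C(C)=C\CO[Si](c1ccccc1)(c1ccccc1)C(C)(C)C | intermediate
16 | (2Z,6R,10R)-3,6,10,11-tetramethyl-7-methylidenedodeca-2,11-dien-1-ol | C=C(C)[C@H](C)CCC(=C)[C@H](C)CC/C(C)=C\CO | intermediate
17 | {(2R,3S)-3-methyl-3-[(3R,7R)-3,7,8-trimethyl-4-methylidenenon-8-en-1-yl]oxiran-2-yl}methanol | C=C(C)[C@H](C)CCC(=C)[C@H](C)CC[C@]1(C)O[C@@H]1CO | intermediate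
18 | {(2R,3S)-3-methyl-3-[(3R,7R)-3,7,8-trimethyl-4-methylidenenon-8-en-1-yl]oxiran-2-yl}methyl trifluoromethanesulfonate | C=C(C)[C@H](C)CCC(=C)[C@H](C)CC[C@]1(C)O[C@@H]1COS(=O)(=O)C(F)(F)F | intermediate
19 | (2E,6E)-farnesol, (2E,6E)-3,7,11-trimethyldodeca-2,6,10-trien-1-ol | CC(C)=CCC/C(C)=C/CC/C(C)=C/CO | starting material
20 | tert-butyldiphenyl{[(2E,6E)-3,7,11-trimethyldodeca-2,6,10-trien-1-yl]oxy}silane | CC(C)=CCC/C(C)=C/CC/C(C)=C/CO[Si](c1ccccc1)(c1ccccc1)C(C)(C)C | intermediate
21 | (2E,6E,10E)-12-[(tert-butyldiphenylsilyl)oxy]-2,6,10-trimethyldodeca-2,6,10-trien-1-ol | OC/C(C)=C/CC/C(C)=C/CC/C(C)=C/CO[Si](c1ccccc1)(c1ccccc1)C(C)(C)C | intermediate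
22 | tert-butyl{[(2E,6E,10E)-12-bromo-3,7,11-trimethyldodeca-2,6,10-trien-1-yl]oxy}diphenylsilane | BrC/C(C)=C/CC/C(C)=C/CC/C(C)=C/CO[Si](c1ccccc1)(c1ccccc1)C(C)(C)C | intermediate
23 | tert-butyldiphenyl{[(2E,6E,10S)-3,7,10,11-tetramethyldodeca-2,6,11-trien-1-yl]oxy}silane | C=C(C)[C@@H](C)CC/C(C)=C/CC/C(C)=C/CO[Si](c1ccccc1)(c1ccccc1)C(C)(C)C | intermediate
24 | (2E,6E,10S)-3,7,10,11-tetramethyldodeca-2,6,11-trien-1-ol | C=C(C)[C@@H](C)CC/C(C)=C/CC/C(C)=C/CO | intermediate
25 | (3S,6E,10E)-12-bromo-2,3,6,10-tetramethyldodeca-1,6,10-triene | C=C(C)[C@@H](C)CC/C(C)=C/CC/C(C)=C/CBr | intermediate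
26 | {[(2E,6E,10S)-3,7,10,11-tetramethyldodeca-2,6,11-trien-1-yl]sulfonyl}benzene | C=C(C)[C@@H](C)CC/C(C)=C/CC/C(C)=C/CS(=O)(=O)c1ccccc1 | intermediate
27 | α-lithio derivative of 26 (not isolated) | C=C(C)[C@@H](C)CC/C(C)=C/CC/C(C)=C/C([Li])S(=O)(=O)c1ccccc1 | intermediate
28 | (2S,3R)-2-methyl-3-[(3E,7E,11S)-2-(benzenesulfonyl)-4,8,11,12-tetramethyltrideca-3,7,12-trien-1-yl]-2-[(3R,7R)-3,7,8-trimethyl-4-methylidenenon-8-en-1-yl]oxirane (both C13 epimers) | C=C(C)[C@H](C)CCC(=C)[C@H](C)CC[C@]1(C)O[C@@H]1CC(S(=O)(=O)c1ccccc1)/C=C(\C)CC/C=C(\C)CC[C@H](C)C(=C)C | intermediate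
29 | (2S,3R)-2-methyl-3-[(3E,7E,11S)-4,8,11,12-tetramethyltrideca-3,7,12-trien-1-yl]-2-[(3R,7R)-3,7,8-trimethyl-4-methylidenenon-8-en-1-yl]oxirane (CNP0301430.1) | C=C(C)[C@H](C)CCC(=C)[C@H](C)CC[C@]1(C)O[C@@H]1CC/C=C(\C)CC/C=C(\C)CC[C@H](C)C(=C)C | target

## Step count and least certain steps

Total step count: 21. Longest linear sequence: 13 steps (1 → 29 through steps 1–3, 5–12, 20 and 21); the right half contributes steps 13–19 and the phosphonate step 4 as side branches.

Step 9 (key step). The likely failures are competing direct SN2 substitution at one or both sites, and weaker facial discrimination at the internal site, whose β-substituent is a CH2 chain and not a methyl group; either would contaminate 15 with regio- or diastereomers that are hard to remove. A change of leaving group and ligand class (allylic chloride, copper thiophene-carboxylate, phosphoramidite) is the first adjustment. The fallback changes the approach and uses only substrate-bound, stereospecific steps; it sets out from 13 and returns at 15. A two-fold Sharpless epoxidation of 13 with L-(+)-diethyl tartrate should give the bis-epoxy diol F1. Trimethylaluminium should open each oxirane at the secondary carbon (C3 and C7) with inversion, directed by the aluminium alkoxide, to give the tetraol F2 with both methyl centres R. Thiocarbonyldiimidazole would convert the two 1,2-diols into the bis(thionocarbonate) F3, and Corey–Winter olefination (trimethyl phosphite, heat) would release both 1,1-disubstituted alkenes to give 15.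

Step 16. The same loss of regio- or enantiocontrol can occur at the single site of 22. The fallback sets out from 21 and returns at 23. Sharpless epoxidation of 21 with D-(−)-diethyl tartrate should give the epoxy alcohol F4; trimethylaluminium opening at C22 with inversion should give the diol F5 (22S); thiocarbonyldiimidazole would give the thionocarbonate F6, and Corey–Winter olefination would give 23.

Step 21. Hydride opening of the oxirane may compete with the palladium cycle, and slow hydride capture would allow η3–η1 isomerisation with erosion of the C14=C15 geometry or elimination to a diene. The fallback avoids both sulfone and hydride; it sets out from 24 and 18 and returns at 29. The alcohol 24 would be converted with N-chlorosuccinimide and dimethyl sulfide into the allylic chloride F14. F14 would be treated with activated barium (from BaI2 and lithium biphenylide) in THF at −78 °C to give the allylbarium chloride F15, used in the flask. Such reagents couple at the α-carbon with retention of the E geometry, so addition of the triflate 18 at −78 °C should give 29 directly.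

Step 5. Incomplete E selectivity is possible with an α-branched phosphonate, and the isomers may be tedious to separate; the wrong geometry would invert the facial sense at C7 in step 9. The fallback fixes the geometry by mechanism; it sets out from 5 and returns at 13. Ohira–Bestmann homologation of 5 would give the terminal alkyne F7, and lithiation followed by paraformaldehyde the propargylic alcohol F8. Copper(I)-catalysed anti-carbomagnesiation of F8 with the Grignard reagent F9 (from 7 and magnesium) places the new chain on the carbinol-bearing carbon through a five-membered magnesium alkoxide chelate, which after hydrolysis should give the allylic alcohol F10 with CH2OH trans to C8. Selenium dioxide/t-BuOOH oxidation of F10 with a borohydride finish would give 13.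

Step 6. Oxidation at a wrong allylic position, over-oxidation or low conversion would waste material at a late stage of the left half. The fallback replaces C–H oxidation by C–C bond formation; it sets out from 11 and returns at 13. Selective epoxidation of the isopropylidene alkene of 11 with mCPBA would give the epoxide F11, and periodic acid cleavage the aldehyde F12. Wittig reaction with ethyl 2-(triphenylphosphoranylidene)propanoate should give the (E,E)-diester F13, and DIBAL-H reduction of both esters would give 13.

## Further compounds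

F1 | step 9 | (2S,3S,6S,7S,10Z)-12-[(tert-butyldiphenylsilyl)oxy]-2,3:6,7-diepoxy-6-(hydroxymethyl)-2,10-dimethyldodec-10-en-1-ol | OC[C@]1(C)O[C@H]1CC[C@@]2(CO)O[C@H]2CC/C(C)=C\CO[Si](c3ccccc3)(c3ccccc3)C(C)(C)C
F2 | step 9 | (2R,3R,6R,7R,10Z)-12-[(tert-butyldiphenylsilyl)oxy]-6-(hydroxymethyl)-2,3,7,10-tetramethyldodec-10-ene-1,2,6-triol | OC[C@](C)(O)[C@H](C)CC[C@@](CO)(O)[C@H](C)CC/C(C)=C\CO[Si](c1ccccc1)(c1ccccc1)C(C)(C)C
F3 | step 9 | bis(cyclic thionocarbonate) of F2 [two 1,3-dioxolane-2-thione rings over O1/O2 and O6/O6a] | S=C1OC[C@](C)(O1)[C@H](C)CC[C@]2(COC(=S)O2)[C@H](C)CC/C(C)=C\CO[Si](c3ccccc3)(c3ccccc3)C(C)(C)C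
F4 | step 16 | (2R,3R,6E,10E)-12-[(tert-butyldiphenylsilyl)oxy]-2,3-epoxy-2,6,10-trimethyldodeca-6,10-dien-1-ol | OC[C@@]1(C)O[C@@H]1CC/C(C)=C/CC/C(C)=C/CO[Si](c2ccccc2)(c2ccccc2)C(C)(C)C
F5 | step 16 | (2S,3S,6E,10E)-12-[(tert-butyldiphenylsilyl)oxy]-2,3,6,10-tetramethyldodeca-6,10-diene-1,2-diol | OC[C@@](C)(O)[C@@H](C)CC/C(C)=C/CC/C(C)=C/CO[Si](c1ccccc1)(c1ccccc1)C(C)(C)C
F6 | step 16 | cyclic thionocarbonate of F5 (1,3-dioxolane-2-thione) | S=C1OC[C@@](C)(O1)[C@@H](C)CC/C(C)=C/CC/C(C)=C/CO[Si](c2ccccc2)(c2ccccc2)C(C)(C)C
F7 | step 5 | tert-butyl{[(2Z)-3-methylhept-2-en-6-yn-1-yl]oxy}diphenylsilane | C#CCC/C(C)=C\CO[Si](c1ccccc1)(c1ccccc1)C(C)(C)C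
F8 | step 5 | (6Z)-8-[(tert-butyldiphenylsilyl)oxy]-6-methyloct-6-en-2-yn-1-ol | OCC#CCC/C(C)=C\CO[Si](c1ccccc1)(c1ccccc1)C(C)(C)C
F9 | step 5 | (4-methylpent-3-en-1-yl)magnesium bromide | CC(C)=CCC[Mg]Br
F10 | step 5 | (2E,6Z)-8-[(tert-butyldiphenylsilyl)oxy]-6-methyl-2-(4-methylpent-3-en-1-yl)octa-2,6-dien-1-ol | OC/C(CCC=C(C)C)=C/CC/C(C)=C\CO[Si](c1ccccc1)(c1ccccc1)C(C)(C)C
F11 | step 6 | ethyl (2E,6Z)-8-[(tert-butyldiphenylsilyl)oxy]-2-[2-(3,3-dimethyloxiran-2-yl)ethyl]-6-methylocta-2,6-dienoate (racemic) | CCOC(=O)/C(CCC1OC1(C)C)=C/CC/C(C)=C\CO[Si](c2ccccc2)(c2ccccc2)C(C)(C)C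
F12 | step 6 | ethyl (2E,6Z)-8-[(tert-butyldiphenylsilyl)oxy]-6-methyl-2-(3-oxopropyl)octa-2,6-dienoate | CCOC(=O)/C(CCC=O)=C/CC/C(C)=C\CO[Si](c1ccccc1)(c1ccccc1)C(C)(C)C
F13 | step 6 | ethyl (2E,6E,10Z)-12-[(tert-butyldiphenylsilyl)oxy]-6-(ethoxycarbonyl)-2,10-dimethyldodeca-2,6,10-trienoate | CCOC(=O)/C(C)=C/CC/C(C(=O)OCC)=C\CC/C(C)=C\CO[Si](c1ccccc1)(c1ccccc1)C(C)(C)C
F14 | step 21 | (3S,6E,10E)-12-chloro-2,3,6,10-tetramethyldodeca-1,6,10-triene | C=C(C)[C@@H](C)CC/C(C)=C/CC/C(C)=C/CCl
F15 | step 21 | chlorido[(2E,6E,10S)-3,7,10,11-tetramethyldodeca-2,6,11-trien-1-yl]barium | C=C(C)[C@@H](C)CC/C(C)=C/CC/C(C)=C/C[Ba]Cl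
A1 | alternative 1 | (2Z,6R,10R)-1-[(tert-butyldiphenylsilyl)oxy]-3,6,10,11-tetramethyldodeca-2,11-dien-7-one | C=C(C)[C@H](C)CCC(=O)[C@H](C)CC/C(C)=C\CO[Si](c1ccccc1)(c1ccccc1)C(C)(C)C
A2 | alternative 1 | (2R,6Z)-8-[(tert-butyldiphenylsilyl)oxy]-N-methoxy-N,2,6-trimethyloct-6-enamide | CON(C)C(=O)[C@H](C)CC/C(C)=C\CO[Si](c1ccccc1)(c1ccccc1)C(C)(C)C
A3 | alternative 1 | (3R)-5-bromo-2,3-dimethylpent-1-ene | C=C(C)[C@H](C)CCBr
A4 | alternative 2 | (2E)-2-methylbut-2-en-1-ol | C/C=C(\C)CO
A5 | alternative 2 | ethyl 3,4-dimethylpent-4-enoate (racemic) | CCOC(=O)CC(C)C(C)=C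
A6 | alternative 3 | (2E,6E,10Z,14E,18E,22E)-1,24-dibromo-6-(bromomethyl)-2,10,15,19,23-pentamethyltetracosa-2,6,10,14,18,22-hexaene | BrC/C(C)=C/CC/C(CBr)=C\CC/C(C)=C\CC/C=C(\C)CC/C=C(\C)CC/C=C(\C)CBr
A7 | alternative 3 | (3R,7R,10Z,14E,18E,22R)-2,3,7,10,15,19,22,23-octamethyl-6-methylidenetetracosa-1,10,14,18,23-pentaene | C=C(C)[C@H](C)CCC(=C)[C@H](C)CC/C(C)=C\CC/C=C(\C)CC/C=C(\C)CC[C@@H](C)C(=C)C
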